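Assumption: (S)-α-ionone **1** is bought as the single enantiomer (it is produced from racemic α-ionone by lipase-mediated resolution), and its preparation is not counted as a step.

## The problem

The target **25** is a labdane. Ring A (C1–C5, C10, gem-dimethyl at C4) is trans-fused to ring B (C5–C10), which carries an exocyclic methylene (C8=C17). C9 bears a chain with an acetoxy stereocentre at C11 and an (E)-3-methyl-2-enoate (C13=C14–C15). Three contiguous ring stereocentres must be set: C5, the quaternary C10 and C9, with the C5 and C10 arms trans and the C9 chain equatorial. C5 can direct C10 because the two are neighbours, and the finished ring fusion can direct C9. C11 lies outside the ring next to the congested C9, so it needs reagent control. The methylene migrates into the ring under acid, and C9–H is allylic and becomes enolisable as soon as C11 is a carbonyl. The C12 protons are γ to the ester, so base can eliminate the C11 acetate, and the trisubstituted alkene must get its E geometry from the mechanism of its formation. The feature that opens the route is that C8 is bonded directly to C9 and C9 carries C11 at an oxygenated level. C8–C9 is therefore the α-alkenyl bond of a C11 ketone, and α-ionone already supplies ring A with C5 and the four-carbon arm C6–C7–C8(–C17).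

## Retrosynthesis

**Acetate (25 → 24).** The C11–O acyl bond is cut last. The acetate would not survive base because of the acidic C12 protons, so it is put on the hydroxy ester **24** by a mild acylation.

**Enoate (24 → 22).** The C13–CH3 and C14–C15 bonds are cut together, which leads back to the terminal alkyne **22**. Syn-methylmetalation of the alkyne followed by acylation of the alkenylmetal fixes the E geometry by mechanism. The neighbouring cut, C12–C13 by alkenylation of the C12 enolate of **16** with a β-halo-enoate, is shorter. It was rejected because it passes through a ketone whose C12 protons are also γ to the ester. Such a product is deprotonated by the enolate that makes it, and alkene position and geometry are then lost. In the chosen order C11 is already an alcohol when the enoate appears.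

**C12–C13 (22 → 21).** The alkyne is attached by opening the terminal epoxide **21** at its CH2 carbon. This asks only for an SN2 reaction at a primary carbon and does not touch C11.

**C11 stereocentre (21 → 19 → 16).** The epoxide comes from bromohydrin **20** and hence from bromomethyl ketone **19** by oxazaborolidine reduction. The hindered decalin carbon and CH2Br are a well-differentiated pair for the catalyst. **19** comes from methyl ketone **16** through its kinetic C12 enolate.

**Key disconnection (16 → 15).** The C8–C9 bond is cut, which opens ring B to the keto enol triflate **15**. Against a cut at C9–C10 or C5–C10, this one leaves ring A complete with C5 and C10 in place, and the precursor has no ring B and no C9 stereocentre. The forward reaction must join an sp2 carbon to the α-carbon of a ketone, leave the methylene where it is and choose C9 over C12.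

**Differentiating two methyl ketones (15 → 14 → 12).** C8 and C11 are both methyl ketones, and base cannot tell them apart. C11 is therefore carried as a 1,1-disubstituted alkene while C8 is enolised and sulfonylated (**12 → 14**). Oxidative cleavage that prefers the electron-rich alkene then reveals the ketone (**14 → 15**). This costs two steps, whereas a reduce–protect–deprotect–oxidise detour would cost four.

**Masking and saturation (12 → 11 → 10 → 9).** The C8 ketone is released from its dioxolane, the C11 methylidene comes from the ketone **10** by Wittig reaction, and **10** comes from **9** by hydrogenation of C1=C2.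

**Quaternary C10 (9 → 6 + 7).** The C9–C10 bond is cut by a Claisen transform to allylic alcohol **6** and 2-methoxypropene **7**. The [3,3] shift carries the configuration of the carbinol carbon C2 across to C10, and the C2 oxygen ends as the C11 carbonyl oxygen. A conjugate addition to enone **5** would instead leave a C2 carbonyl to be removed.

**Back to the chiral pool (6 → 5 → 4 → 3 → 1).** The alcohol comes from enone **5**, the enone by allylic oxidation of **4**, and **4** from (S)-α-ionone **1** by conjugate reduction and ketalisation. The side chain is saturated first because a C6=C7 alkene would form a 1,5-diene with C1=C2 after the Claisen step and could undergo Cope rearrangement at that temperature.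

## Roads not taken

**Alternative 1:** The cut removes C5–C10 and C8–C9 together and opens both rings to the acyclic triene imide **A1**. In **A1** an (E)-trisubstituted N-enoyl oxazolidinone (C9=C10) is tethered through C1–C4 to an (E,E)-diene (C5–C8) that ends in the C17 silyl ether. Forward, Me2AlCl activates the imide and an intramolecular Diels–Alder reaction gives the trans-fused octalin imide **A2**.
- Merits: both rings and C5, C10 and C9 are made in one step from an achiral chain under auxiliary control. C11 arrives as an acyl group that can be reduced to the aldehyde, from which a vinylogous aldol addition would add C12–C15 and the C11 hydroxyl in one operation. That end game is shorter than the one chosen here.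
- Weak points: the dienophile is β,β-disubstituted and must create the quaternary C10, while the diene terminus C5 sits next to the gem-dimethyl carbon. Both new bonds therefore form at congested carbons. β,β-Disubstituted enoyl imides also hold the planar chelated form poorly, and a four-atom tether tends to give mixtures of ring fusions.
- After the cycloaddition the C6=C7 alkene must be saturated, and the C8 stereocentre is destroyed again when C17–OH is eliminated to the methylene.
- Comparison: **A2** is reached in fewer steps and more convergently than **16**. The chosen plan offers stereo-determining steps that each act at one hindered centre at a time, and it delivers the methylene in place.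

**Alternative 2:** The cut removes C4–C5 and C9–C10 and leads to the epoxy diene **A3**. Forward, Cp2TiCl opens the (S)-epoxide to the tertiary C4 radical, two 6-endo cyclisations follow, and the tertiary C8 radical is captured by a second trivalent titanium and eliminates to the exocyclic alkene of **A4**.
- Merits: this is the shortest way to the decalin. The precursor is an epoxyfarnesyl-type chain, the chair–chair closure gives the trans fusion and an equatorial C9 substituent, the methylene is the normal end of such cascades, and no acid is present.
- Weak points: a C3 hydroxyl is made that the target lacks and that costs a two-step radical deoxygenation. Radical bicyclisations of this kind usually give modest yields beside monocyclic, reduced and alkene-isomeric products. The ring stereocentres depend on the epoxide alone and are unrelated to C11, so any shortfall in epoxide purity appears as diastereomers. The C12 oxygen must later be exchanged for carbon through an epoxide, so the end game is no shorter than the chosen one.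
- Comparison: in step count to the bicyclic core this road is clearly better. The chosen plan gives **16** without surplus functionality, sets each stereocentre in a separate step that can be checked, and closes ring B on a substrate that can only give the trans-fused ring.

**Alternative 3:** The cut removes C9–C10 and leads to the phenol **A5**. Forward, PhI(OAc)2 in hexafluoroisopropanol (or a carbon anode) gives a phenoxonium ion. Its para carbon C10 is attacked by C9 of the allylsilane, and loss of silicon releases the C8=C17 methylene in dienone **A6**.
- Merits: ring B, the quaternary C10 and the methylene are made in one step, which is more than the chosen key step achieves, and the aromatic precursor is easy to assemble.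
- Weak points: ring A of **A6** is far from the target. It has a C3 carbonyl, two alkenes, only one methyl on C4 and an sp2 C5. Reductive methylation, saturation of C1=C2 and removal of the carbonyl mean four or more strongly reducing or basic steps next to the exocyclic alkene and the allylic C9–H.
- The phenoxonium ion is flat, so the faces at C10 and C9 are chosen only by the C11 dioxolane through allylic strain. The acidic fluorinated medium also invites dienone–phenol rearrangement.
- Comparison: the ring closure itself forms more in one step than the chosen one. The chosen plan offers a cyclisation product, **16**, whose ring A is already final because C4, C5 and C10 were arranged before ring closure.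

Key step: step 11

## Route

Step 1
Reactants: 1 (S)-α-ionone
Product: 3 (S)-dihydro-α-ionone [(S)-4-(2,6,6-trimethylcyclohex-2-en-1-yl)butan-2-one], via triethylsilyl enol ether 2 (not isolated)
Conditions: Et3SiH, RhCl(PPh3)3 (1 mol %), toluene, 60 °C; then 1 M HCl, THF, rt
Reagents that add atoms: none
Why: Rhodium-catalysed 1,4-hydrosilylation of the enone (conjugate reduction) gives the silyl enol ether, which dilute acid hydrolyses to the saturated ketone; the trisubstituted ring alkene does not react and the ring stereocentre (later C5) is untouched.

Step 2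
Reactants: 3 (S)-dihydro-α-ionone
Product: 4 2-methyl-2-{2-[(1S)-2,6,6-trimethylcyclohex-2-en-1-yl]ethyl}-1,3-dioxolane
Conditions: ethylene glycol, pyridinium p-toluenesulfonate (cat.), benzene, reflux, Dean–Stark trap
Reagents that add atoms: ethylene glycol OCCO
Why: Acid-catalysed ketalisation with azeotropic removal of water; the mild pyridinium acid should not move the ring alkene to the tetrasubstituted position.

Step 3
Reactants: 4 dioxolane of dihydro-α-ionone
Product: 5 (4S)-3,5,5-trimethyl-4-[2-(2-methyl-1,3-dioxolan-2-yl)ethyl]cyclohex-2-en-1-one
Conditions: t-BuOOH (70 % aq., 5 equiv), Rh2(cap)4 (dirhodium tetrakis(caprolactamate), 1 mol %), K2CO3, CH2Cl2, rt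
Reagents that add atoms: tert-butyl hydroperoxide CC(C)(C)OO
Why: Allylic oxidation by the tert-butylperoxyl radical: hydrogen is taken from the open allylic CH2 (C2) and not from the shielded tertiary C5–H, and the allylic peroxide collapses to the enone; this oxidation is established on the α-ionone ring.

Step 4
Reactants: 5 enone
Product: 6 (1S,4S)-3,5,5-trimethyl-4-[2-(2-methyl-1,3-dioxolan-2-yl)ethyl]cyclohex-2-en-1-ol (hydroxyl trans to the side chain)
Conditions: LiBH(s-Bu)3, THF, −78 °C; aq. NH4Cl
Reagents that add atoms: none
Why: 1,2-Reduction of a β,β-disubstituted enone by a bulky borohydride. With the side chain pseudo-axial (it avoids A(1,2) strain with the C10 methyl) the axial methyl of C4 covers the α face of the carbonyl, so hydride should enter from the β face and leave the hydroxyl α, trans to the side chain.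

Step 5
Reactants: 6 trans-allylic alcohol; 7 2-methoxypropene
Product: 9 1-[(1S,6S)-1,5,5-trimethyl-6-[2-(2-methyl-1,3-dioxolan-2-yl)ethyl]cyclohex-2-en-1-yl]propan-2-one, via allyl isopropenyl ether 8 (not isolated)
Conditions: 2-methoxypropene (10 equiv), propionic acid (5 mol %), xylene, sealed tube, 135 °C
Reagents that add atoms: none
Why: Ketal Claisen (Saucy–Marbet-type) rearrangement: acid-catalysed exchange with 7 and loss of methanol give ether 8, whose [3,3] shift forms C9–C10 on the face from which the C2–O bond leaves. The suprafacial 1,3-transfer puts the acetonyl group α on C10, trans to the C5 arm, creates the quaternary centre and moves the alkene to C1=C2; the former C2 oxygen becomes the C11 carbonyl oxygen.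

Step 6
Reactants: 9 Claisen ketone
Product: 10 1-[(1R,2S)-1,3,3-trimethyl-2-[2-(2-methyl-1,3-dioxolan-2-yl)ethyl]cyclohexyl]propan-2-one
Conditions: H2 (1 atm), 10 % Pd/C, EtOAc, rt
Reagents that add atoms: none
Why: Heterogeneous hydrogenation of the cis-disubstituted ring alkene; ketone and dioxolane are inert and no stereocentre is formed.

Step 7
Reactants: 10 saturated keto dioxolane
Product: 11 2-methyl-2-{2-[(1S,2R)-2,6,6-trimethyl-2-(2-methylprop-2-en-1-yl)cyclohexyl]ethyl}-1,3-dioxolane
Conditions: Ph3PCH3Br, KOt-Bu, THF, 0 °C to 50 °C
Reagents that add atoms: methyltriphenylphosphonium bromide C[P+](c1ccccc1)(c1ccccc1)c1ccccc1.[Br-]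
Why: Wittig methylenation of the methyl ketone. It stores the C11 carbonyl as a 1,1-disubstituted alkene, which is blind to the base of step 9 and is reopened in step 10.

Step 8
Reactants: 11 methallyl dioxolane
Product: 12 4-[(1S,2R)-2,6,6-trimethyl-2-(2-methylprop-2-en-1-yl)cyclohexyl]butan-2-one
Conditions: 2 M HCl, THF, rt
Reagents that add atoms: water O
Why: Hydrolysis of the dioxolane by dilute aqueous acid at room temperature; the isolated 1,1-disubstituted alkene should neither hydrate nor migrate under these conditions.

Step 9
Reactants: 12 methallyl methyl ketone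
Product: 14 4-[(1S,2R)-2,6,6-trimethyl-2-(2-methylprop-2-en-1-yl)cyclohexyl]but-1-en-2-yl trifluoromethanesulfonate, via lithium enolate 13 (not isolated)
Conditions: LiN(i-Pr)2 (1.1 equiv), THF, −78 °C; then N-(5-chloropyridin-2-yl)bis(trifluoromethanesulfonyl)imide (Comins reagent), −78 °C to 0 °C
Reagents that add atoms: N-(5-chloropyridin-2-yl)bis(trifluoromethanesulfonyl)imide O=S(=O)(N(c1ccc(Cl)cn1)S(=O)(=O)C(F)(F)F)C(F)(F)F
Why: Kinetic deprotonation of the methyl ketone at its methyl group (C17) by the hindered amide and O-sulfonylation of the enolate give the 2-triflyloxy-1-alkene; the minor internal triflate is removed by chromatography.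

Step 10
Reactants: 14 methallyl enol triflate
Product: 15 4-[(1S,2R)-2,6,6-trimethyl-2-(2-oxopropyl)cyclohexyl]but-1-en-2-yl trifluoromethanesulfonate
Conditions: OsO4 (2 mol %), NaIO4 (4 equiv), 2,6-lutidine, dioxane/H2O (3:1), rt
Reagents that add atoms: sodium periodate [Na+].[O-]I(=O)(=O)=O
Why: Lemieux–Johnson cleavage (osmium-catalysed dihydroxylation, periodate cleavage, lutidine buffer): OsO4 attacks the electron-rich 1,1-dialkyl alkene far faster than the alkene of the enol triflate, which carries a strongly electron-withdrawing sulfonate.

Step 11
Reactants: 15 keto enol triflate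
Product: 16 1-[(1S,4aS,8aS)-5,5,8a-trimethyl-2-methylidenedecahydronaphthalen-1-yl]ethan-1-one
Conditions: Pd(PPh3)4 (10 mol %), KOPh (1.5 equiv), THF, 65 °C
Reagents that add atoms: none
Why: Zerovalent palladium adds oxidatively to the C8–O bond of the enol triflate; phenoxide replaces triflate on palladium and enolises the methyl ketone reversibly on both sides. The C9 enolate binds the metal through carbon to give a seven-membered palladacycle, and reductive elimination forms C8–C9 and returns zerovalent palladium. The closest known reaction type is the intramolecular palladium-catalysed α-alkenylation of ketones with alkenyl halides or triflates under Pd(PPh3)4 and KOPh or KOt-Bu. Ring B closes in a 6-exo mode with respect to the enolate: the enolate C=C stays outside the new ring, and C8 enters it with its methylene exocyclic. Regioselectivity needs no help from acidity, because the C12 enolate could only close an eight-membered ring and returns to the ketone. The trans ring fusion is already in the substrate, whose two arms are trans-diequatorial on the chair of ring A. The new stereocentre C9 is controlled by that chair-like closure, in which the acetyl-bearing carbon takes the equatorial site, and by the axial C10 methyl, which should make phenol reprotonate any product enolate at C9 from the α face, that is to the same ketone. The step needs the 1,1-disubstituted alkene to stay out of conjugation with the ketone, which is why a weak base is used and the reaction is stopped at full conversion.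

Step 12
Reactants: 16 methyl ketone
Product: 19 2-bromo-1-[(1S,4aS,8aS)-5,5,8a-trimethyl-2-methylidenedecahydronaphthalen-1-yl]ethan-1-one, via lithium enolate 17 (not isolated), via trimethylsilyl enol ether 18 (not isolated)
Conditions: LiN(i-Pr)2, THF, −78 °C; Me3SiCl, −78 °C to 0 °C; then N-bromosuccinimide, THF, −78 °C
Reagents that add atoms: N-bromosuccinimide O=C1CCC(=O)N1Br
Why: Kinetic deprotonation takes the open C12 methyl and not the tertiary C9–H buried between C8 and the quaternary C10; the enolate is trapped on oxygen and the silyl enol ether is brominated much faster than the 1,1-disubstituted alkene reacts. C9 is never deprotonated, so its configuration holds.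

Step 13
Reactants: 19 bromomethyl ketone
Product: 21 (2R)-2-[(1S,4aS,8aS)-5,5,8a-trimethyl-2-methylidenedecahydronaphthalen-1-yl]oxirane, via bromohydrin 20 (not isolated)
Conditions: (R)-2-methyl-CBS-oxazaborolidine (20 mol %), catecholborane (1.5 equiv), toluene, −78 °C to −40 °C; then 2 M NaOH, MeOH/THF, 0 °C to rt
Reagents that add atoms: none
Why: Corey–Bakshi–Shibata reduction of a bromomethyl ketone: the decalin carbon C9 is the large group and CH2Br the small one, so the (R)-catalyst should deliver hydride to the face that gives the (1R)-bromohydrin (the spatial arrangement of 11S in the target); catecholborane does not hydroborate the alkene. Hydroxide then closes the epoxide by displacement at C12 and leaves C11 untouched.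

Step 14
Reactants: 21 epoxide
Product: 22 (1S)-1-[(1S,4aS,8aS)-5,5,8a-trimethyl-2-methylidenedecahydronaphthalen-1-yl]but-3-yn-1-ol
Conditions: LiC≡CH·H2NCH2CH2NH2 (3 equiv), DMSO, rt
Reagents that add atoms: lithium acetylide [Li]C#C
Why: SN2 opening of the monosubstituted epoxide by acetylide at its CH2 terminus (C12); C11 keeps its configuration.

Step 15
Reactants: 22 homopropargylic alcohol
Product: 24 methyl (2E,5S)-5-hydroxy-3-methyl-5-[(1S,4aS,8aS)-5,5,8a-trimethyl-2-methylidenedecahydronaphthalen-1-yl]pent-2-enoate, via alkenylalane 23 (not isolated)
Conditions: Me3Al (3.5 equiv), Cp2ZrCl2 (0.3 equiv), CH2Cl2, 0 °C to rt; then ClCO2Me, 0 °C to rt; 1 M HCl work-up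
Reagents that add atoms: trimethylaluminium C[Al](C)C; methyl chloroformate COC(=O)Cl
Why: Negishi zirconium-catalysed methylalumination: the first equivalent of Me3Al turns the hydroxyl into an aluminium alkoxide, then methyl and aluminium add syn across the alkyne with methyl on C13 and aluminium on C14. Acylation of the alkenylalane by the chloroformate goes with retention, so C12 and the ester are trans (E); the 1,1-disubstituted C8=C17 alkene does not carbometalate.

Step 16
Reactants: 24 hydroxy ester
Product: 25 methyl (2E,5S)-5-acetoxy-3-methyl-5-[(1S,4aS,8aS)-5,5,8a-trimethyl-2-methylidenedecahydronaphthalen-1-yl]pent-2-enoate (CNP0309821.1)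
Conditions: Ac2O, pyridine, 4-(dimethylamino)pyridine (cat.), CH2Cl2, 0 °C to rt
Reagents that add atoms: acetic anhydride CC(=O)OC(C)=O
Why: Nucleophile-catalysed acylation of the hindered secondary alcohol; it is left to the end and kept free of strong base because the C12 protons are γ to the ester and a C11 acetate could be lost by vinylogous elimination.

## Compound list

1 | (S)-α-ionone, (3E)-4-[(1S)-2,6,6-trimethylcyclohex-2-en-1-yl]but-3-en-2-one | CC(=O)/C=C/[C@@H]1C(C)=CCCC1(C)C | starting material
2 | triethylsilyl enol ether of 3 (mixture of enol ether geometries) | CC[Si](CC)(CC)OC(C)=CC[C@@H]1C(C)=CCCC1(C)C | intermediate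
3 | (S)-4-(2,6,6-trimethylcyclohex-2-en-1-yl)butan-2-one | CC(=O)CC[C@@H]1C(C)=CCCC1(C)C | intermediate
4 | 2-methyl-2-{2-[(1S)-2,6,6-trimethylcyclohex-2-en-1-yl]ethyl}-1,3-dioxolane | CC1(CC[C@@H]2C(C)=CCCC2(C)C)OCCO1 | intermediate
5 | (4S)-3,5,5-trimethyl-4-[2-(2-methyl-1,3-dioxolan-2-yl)ethyl]cyclohex-2-en-1-one | CC1(CC[C@@H]2C(C)=CC(=O)CC2(C)C)OCCO1 | intermediate
6 | (1S,4S)-3,5,5-trimethyl-4-[2-(2-methyl-1,3-dioxolan-2-yl)ethyl]cyclohex-2-en-1-ol | CC1(CC[C@@H]2C(C)=C[C@@H](O)CC2(C)C)OCCO1 | intermediate
7 | 2-methoxypropene | COC(C)=C | starting material
8 | 2-methyl-2-{2-[(1S,4S)-2,6,6-trimethyl-4-(prop-1-en-2-yloxy)cyclohex-2-en-1-yl]ethyl}-1,3-dioxolane | CC1(CC[C@@H]2C(C)=C[C@@H](OC(C)=C)CC2(C)C)OCCO1 | intermediate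
9 | 1-[(1S,6S)-1,5,5-trimethyl-6-[2-(2-methyl-1,3-dioxolan-2-yl)ethyl]cyclohex-2-en-1-yl]propan-2-one | CC1(CC[C@H]2C(C)(C)CC=C[C@]2(C)CC(C)=O)OCCO1 | intermediate
10 | 1-[(1R,2S)-1,3,3-trimethyl-2-[2-(2-methyl-1,3-dioxolan-2-yl)ethyl]cyclohexyl]propan-2-one | CC1(CC[C@H]2C(C)(C)CCC[C@]2(C)CC(C)=O)OCCO1 | intermediate
11 | 2-methyl-2-{2-[(1S,2R)-2,6,6-trimethyl-2-(2-methylprop-2-en-1-yl)cyclohexyl]ethyl}-1,3-dioxolane | CC1(CC[C@H]2C(C)(C)CCC[C@]2(C)CC(C)=C)OCCO1 | intermediate
12 | 4-[(1S,2R)-2,6,6-trimethyl-2-(2-methylprop-2-en-1-yl)cyclohexyl]butan-2-one | CC(=O)CC[C@H]1C(C)(C)CCC[C@]1(C)CC(C)=C | intermediate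
13 | lithium enolate of 12 (terminal, C8=C17) | [Li]OC(=C)CC[C@H]1C(C)(C)CCC[C@]1(C)CC(C)=C | intermediate
14 | 4-[(1S,2R)-2,6,6-trimethyl-2-(2-methylprop-2-en-1-yl)cyclohexyl]but-1-en-2-yl trifluoromethanesulfonate | C=C(OS(=O)(=O)C(F)(F)F)CC[C@H]1C(C)(C)CCC[C@]1(C)CC(C)=C | intermediate
15 | 4-[(1S,2R)-2,6,6-trimethyl-2-(2-oxopropyl)cyclohexyl]but-1-en-2-yl trifluoromethanesulfonate | C=C(OS(=O)(=O)C(F)(F)F)CC[C@H]1C(C)(C)CCC[C@]1(C)CC(C)=O | intermediate
16 | 1-[(1S,4aS,8aS)-5,5,8a-trimethyl-2-methylidenedecahydronaphthalen-1-yl]ethan-1-one | C=C1CC[C@H]2C(C)(C)CCC[C@]2(C)[C@H]1C(C)=O | intermediate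
17 | lithium enolate of 16 (terminal, C11=C12) | C=C1CC[C@H]2C(C)(C)CCC[C@]2(C)[C@H]1C(=C)O[Li] | intermediate
18 | trimethylsilyl enol ether of 16 (terminal, C11=C12) | C=C1CC[C@H]2C(C)(C)CCC[C@]2(C)[C@H]1C(=C)O[Si](C)(C)C | intermediate
19 | 2-bromo-1-[(1S,4aS,8aS)-5,5,8a-trimethyl-2-methylidenedecahydronaphthalen-1-yl]ethan-1-one | C=C1CC[C@H]2C(C)(C)CCC[C@]2(C)[C@H]1C(=O)CBr | intermediate
20 | (1R)-2-bromo-1-[(1S,4aS,8aS)-5,5,8a-trimethyl-2-methylidenedecahydronaphthalen-1-yl]ethan-1-ol | C=C1CC[C@H]2C(C)(C)CCC[C@]2(C)[C@H]1[C@@H](O)CBr | intermediate
21 | (2R)-2-[(1S,4aS,8aS)-5,5,8a-trimethyl-2-methylidenedecahydronaphthalen-1-yl]oxirane | C=C1CC[C@H]2C(C)(C)CCC[C@]2(C)[C@H]1[C@@H]3CO3 | intermediate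
22 | (1S)-1-[(1S,4aS,8aS)-5,5,8a-trimethyl-2-methylidenedecahydronaphthalen-1-yl]but-3-yn-1-ol | C=C1CC[C@H]2C(C)(C)CCC[C@]2(C)[C@H]1[C@@H](O)CC#C | intermediate
23 | (E)-alkenyl(dimethyl)alane of 22 with O–AlMe2 | C=C1CC[C@H]2C(C)(C)CCC[C@]2(C)[C@H]1[C@@H](O[Al](C)C)C/C(C)=C/[Al](C)C | intermediate
24 | methyl (2E,5S)-5-hydroxy-3-methyl-5-[(1S,4aS,8aS)-5,5,8a-trimethyl-2-methylidenedecahydronaphthalen-1-yl]pent-2-enoate | C=C1CC[C@H]2C(C)(C)CCC[C@]2(C)[C@H]1[C@@H](O)C/C(C)=C/C(=O)OC | intermediate
25 | methyl (2E,5S)-5-acetoxy-3-methyl-5-[(1S,4aS,8aS)-5,5,8a-trimethyl-2-methylidenedecahydronaphthalen-1-yl]pent-2-enoate | C=C1CC[C@H]2C(C)(C)CCC[C@]2(C)[C@H]1[C@H](C/C(C)=C/C(=O)OC)OC(C)=O | target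

## Step count and least certain steps

Total: 16 steps. Longest linear sequence: 16 steps, from **1** to **25** (**7** enters as a purchased reagent-level building block).

**Step 11 (key step).** The product's C9–H is both allylic and α to the ketone. Phenoxide can therefore enolise the product, which would let C9 drift to its epimer (the equatorial acetyl isomer is not clearly the more stable one) and let the exocyclic alkene move into conjugation. Phenoxide can also cleave the S–O bond of the triflate before palladium inserts. The fallback closes the ring without base. It sets out from **14** and returns at **16**. LiN(i-Pr)2 (2.2 equiv) eliminates triflate from **14** to give the terminal alkyne F1. The OsO4/NaIO4 cleavage of step 10 then gives the keto alkyne F2. t-BuMe2SiOTf and Et3N convert it mainly into the more substituted (Z)-silyl enol ether F3 (C9=C11). (Ph3P)AuCl/AgBF4 (monovalent gold, 5 mol %) in CH2Cl2/MeOH then brings about the 6-exo-dig addition of C9 to the activated alkyne. Protodeauration leaves the C8=C17 methylene, methanol takes the silyl group, and **16** results. The terminal enol ether isomer cannot cyclise and is returned as F2.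

**Step 5.** The [3,3] shift must build a quaternary carbon while the axial C4 methyl sits under the migrating fragment. Acid-promoted ionisation of the allylic ether with elimination to a diene can therefore outrun the rearrangement. The fallback sets out from **6** and returns at **9**. Eschenmoser–Claisen rearrangement with N,N-dimethylacetamide dimethyl acetal (xylene, 140 °C, no acid) gives the dimethylamide F6. MeLi (THF, −78 °C to 0 °C) converts it into the methyl ketone **9**.

**Step 4.** Hydride delivery may show poor facial selectivity, because the two faces of the carbonyl differ only by the axial C4 methyl and the remote side chain. Any cis alcohol would send the Claisen transfer to the wrong face of C10. The fallback sets out from **5** and returns at **6**. If reduction gives the cis-alcohol F4, Mitsunobu inversion (PPh3, diisopropyl azodicarboxylate, 4-nitrobenzoic acid) gives the trans 4-nitrobenzoate F5. Methanolysis (K2CO3, MeOH) then gives **6**.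

**Step 13.** Catalyst control may be incomplete. The carbonyl is flanked by the very hindered C9, the catalysed reduction may be slow enough for uncatalysed background reduction to compete, and the substrate's own facial bias may oppose the catalyst. The fallback sets out from **19** and returns at **21**. NaBH4 (MeOH, 0 °C) gives the bromohydrin epimers F7 and K2CO3 closes them to the epoxide epimers F8. Hydrolytic kinetic resolution with (salen)Co(OAc) (trivalent cobalt), using the catalyst enantiomer that consumes the unwanted C11 series, hydrolyses that epimer to the diol F9 and leaves **21**.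

**Step 15.** The neighbouring aluminium alkoxide may hold back the carboalumination, and the chloroformate may acylate oxygen in competition with the alkenyl–aluminium bond. The fallback sets out from **22** and returns at **24**. The alkenylalane **23** is quenched with iodine to give the (E)-alkenyl iodide F10. Palladium-catalysed methoxycarbonylation (PdCl2(PPh3)2, CO 1 atm, MeOH, K2CO3) then gives **24** with retention of geometry.

## Further compounds

F1 | step 11 | 4-[(1S,2R)-2,6,6-trimethyl-2-(2-methylprop-2-en-1-yl)cyclohexyl]but-1-yne | C#CCC[C@H]1C(C)(C)CCC[C@]1(C)CC(C)=C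
F2 | step 11 | 1-[(1R,2S)-2-(but-3-yn-1-yl)-1,3,3-trimethylcyclohexyl]propan-2-one | C#CCC[C@H]1C(C)(C)CCC[C@]1(C)CC(C)=O
F3 | step 11 | (Z)-tert-butyldimethylsilyl enol ether of F2 (C9=C11) | C#CCC[C@H]1C(C)(C)CCC[C@]1(C)/C=C(/C)O[Si](C)(C)C(C)(C)C
F4 | step 4 | (1R,4S)-3,5,5-trimethyl-4-[2-(2-methyl-1,3-dioxolan-2-yl)ethyl]cyclohex-2-en-1-ol | CC1(CC[C@@H]2C(C)=C[C@H](O)CC2(C)C)OCCO1
F5 | step 4 | (1S,4S)-3,5,5-trimethyl-4-[2-(2-methyl-1,3-dioxolan-2-yl)ethyl]cyclohex-2-en-1-yl 4-nitrobenzoate | CC1(CC[C@@H]2C(C)=C[C@@H](OC(=O)c3ccc(cc3)[N+](=O)[O-])CC2(C)C)OCCO1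
F6 | step 5 | N,N-dimethyl-2-[(1S,6S)-1,5,5-trimethyl-6-[2-(2-methyl-1,3-dioxolan-2-yl)ethyl]cyclohex-2-en-1-yl]acetamide | CC1(CC[C@H]2C(C)(C)CC=C[C@]2(C)CC(=O)N(C)C)OCCO1
F7 | step 13 | 2-bromo-1-[(1S,4aS,8aS)-5,5,8a-trimethyl-2-methylidenedecahydronaphthalen-1-yl]ethan-1-ol, both C11 epimers | C=C1CC[C@H]2C(C)(C)CCC[C@]2(C)[C@H]1C(O)CBr
F8 | step 13 | 2-[(1S,4aS,8aS)-5,5,8a-trimethyl-2-methylidenedecahydronaphthalen-1-yl]oxirane, both C11 epimers | C=C1CC[C@H]2C(C)(C)CCC[C@]2(C)[C@H]1C3CO3
F9 | step 13 | (1S)-1-[(1S,4aS,8aS)-5,5,8a-trimethyl-2-methylidenedecahydronaphthalen-1-yl]ethane-1,2-diol | C=C1CC[C@H]2C(C)(C)CCC[C@]2(C)[C@H]1[C@H](O)CO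
F10 | step 15 | (1S,3E)-4-iodo-3-methyl-1-[(1S,4aS,8aS)-5,5,8a-trimethyl-2-methylidenedecahydronaphthalen-1-yl]but-3-en-1-ol | C=C1CC[C@H]2C(C)(C)CCC[C@]2(C)[C@H]1[C@@H](O)C/C(C)=C/I
A1 | alternative 1 | (4S)-4-benzyl-3-[(2E,8E,10E)-12-(tert-butyldimethylsilyloxy)-3,7,7-trimethyldodeca-2,8,10-trienoyl]oxazolidin-2-one | CC(C)(C)[Si](C)(C)OC/C=C/C=C/C(C)(C)CCC/C(C)=C/C(=O)N1[C@@H](Cc2ccccc2)COC1=O
A2 | alternative 1 | trans-fused octalin imide with C6=C7 alkene, C17 silyl ether and C11 acyl oxazolidinone | CC(C)(C)[Si](C)(C)OC[C@H]1C=C[C@H]2C(C)(C)CCC[C@]2(C)[C@H]1C(=O)N3[C@@H](Cc4ccccc4)COC3=O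
A3 | alternative 2 | (4R)-4-[(1E,5E)-8-[(2S)-3,3-dimethyloxiran-2-yl]-2,6-dimethylocta-1,5-dien-1-yl]-2,2-dimethyl-1,3-dioxolane | CC1(C)O[C@H]1CC/C(C)=C/CC/C(C)=C/[C@@H]2COC(C)(C)O2
A4 | alternative 2 | 3-hydroxy-8(17)-ene trans-decalin with the C11–C12 acetonide | C=C1CC[C@H]2C(C)(C)[C@@H](O)CC[C@]2(C)[C@H]1[C@@H]3COC(C)(C)O3
A5 | alternative 3 | 3-[(3Z)-4-[(4R)-2,2-dimethyl-1,3-dioxolan-4-yl]-3-(trimethylsilylmethyl)but-3-en-1-yl]-2,4-dimethylphenol | Cc1c(O)ccc(C)c1CC/C(C[Si](C)(C)C)=C/[C@@H]1COC(C)(C)O1
A6 | alternative 3 | ring-fused 4-methylcyclohexa-2,5-dienone with 8(17)-methylene ring B and the C11–C12 acetonide | C=C1CCC2=C(C)C(=O)C=C[C@]2(C)[C@H]1[C@@H]3COC(C)(C)O3
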